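**Plan**
1. Retrosynthesis: the C3–OH bond is removed first (flavonol back to the flavone C2=C3 alkene). Ring C is then cut at O1–C8a, C4–C4a and O1–C2, leaving 3,5-dimethoxy-4,6-dimethylbenzyne and 3-(2-methoxyphenyl)propiolic acid.
2. Enabling feature: ring A carries O1 on C8a and the acyl carbon C4 on the adjacent C4a. The C5 methoxy group next to C4a polarises an aryne spanning C4a–C8a so that oxygen goes to C8a.
3. Forward: the ring A aryne precursor is built from 2,6-dimethoxytoluene by C–H borylation/oxidation, ortho-formylation, hydrogenolysis to the C-methyl, bromination and retro-Brook silylation/triflation. Ring B arrives intact in the acid made from 2-ethynylanisole and CO2.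
4. The aryne insertion joins the two fragments and closes ring C in one operation. Dimethyldioxirane epoxidation and acid-induced epoxide opening then install the C3 hydroxyl.
5. Stereochemistry: the target has no stereocentre. The only stereogenic intermediate, the 2,3-epoxide, is racemic and is aromatised in the same step.

Key step: step 7

Remark: chromone numbering (O1, C2, C3, C4, C4a, C5–C8, C8a) is used throughout; ring A is the benzo ring, ring B the 2-methoxyphenyl group and ring C the pyranone.

**Step 1**
Reactants: 1 2,6-dimethoxytoluene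
Product: 3 3,5-dimethoxy-4-methylphenol, via aryl pinacol boronate 2 (not isolated)
Conditions: B2pin2 (0.6 equiv), [Ir(OMe)(cod)]2 (1.5 mol %), dtbpy (3 mol %), THF, 80 °C; then 2KHSO5·KHSO4·K2SO4, acetone/H2O, rt
Reagents that add atoms: bis(pinacolato)diboron, CC1(C)OB(OC1(C)C)B1OC(C)(C)C(C)(C)O1 (boryl group of 2 only); potassium peroxymonosulfate, [K+].[O-]S(=O)(=O)OO (phenol oxygen of 3)
Why: Iridium-catalysed aromatic C–H borylation is sterically governed and C4 of 1 is the only ring C–H without an ortho substituent, so the boronate should form meta to both methoxy groups and the one-flask boronate oxidation then gives the phenol.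

**Step 2**
Reactants: 3 3,5-dimethoxy-4-methylphenol
Product: 4 6-hydroxy-2,4-dimethoxy-3-methylbenzaldehyde
Conditions: MgCl2 (2 equiv), Et3N (4 equiv), (CH2O)n (6 equiv), MeCN, reflux; aq. HCl
Reagents that add atoms: formaldehyde (from paraformaldehyde), C=O
Why: The magnesium-mediated ortho-formylation of phenols (Casnati–Skattebøl reaction) delivers formaldehyde only ortho to the phenoxide through a magnesium chelate, and the two ortho sites of 3 are equivalent, so a single salicylaldehyde is expected.

**Step 3**
Reactants: 4 6-hydroxy-2,4-dimethoxy-3-methylbenzaldehyde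
Product: 5 3,5-dimethoxy-2,4-dimethylphenol
Conditions: H2 (3 atm), 10% Pd/C, AcOH, rt
Reagents that add atoms: none
Why: Catalytic hydrogenolysis of an electron-rich ortho-hydroxybenzaldehyde runs through the benzylic alcohol, whose activated C–O bond is cleaved readily in acetic acid to leave the C-methyl group while the aryl methyl ethers stay untouched.

**Step 4**
Reactants: 5 3,5-dimethoxy-2,4-dimethylphenol
Product: 6 2-bromo-3,5-dimethoxy-4,6-dimethylphenol
Conditions: NBS (1.0 equiv), CH2Cl2, −20 → 0 °C
Reagents that add atoms: N-bromosuccinimide, O=C1CCC(=O)N1Br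
Why: Electrophilic aromatic bromination can only take place at the single unsubstituted ring carbon, which is activated by the ortho hydroxyl, the ortho methoxy and the para methoxy group.

**Step 5**
Reactants: 6 2-bromo-3,5-dimethoxy-4,6-dimethylphenol
Product: 9 3,5-dimethoxy-2,4-dimethyl-6-(trimethylsilyl)phenyl trifluoromethanesulfonate, via aryl trimethylsilyl ether 7 (not isolated), via lithium 2-silylphenoxide 8 (not isolated)
Conditions: HMDS, THF, 70 °C, then evaporate; n-BuLi, THF, −78 °C; Tf2O, −78 → 0 °C
Reagents that add atoms: hexamethyldisilazane, C[Si](C)(C)N[Si](C)(C)C; n-butyllithium, [Li]CCCC (lithium of 8 only); trifluoromethanesulfonic anhydride, O=S(=O)(OS(=O)(=O)C(F)(F)F)C(F)(F)F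
Why: O-Silylation, bromine–lithium exchange and the ensuing 1,3 O→C silyl shift (retro-Brook rearrangement) give the ortho-silyl phenoxide, which triflic anhydride traps on oxygen, the standard sequence to ortho-silylaryl triflate aryne precursors.

**Step 6**
Reactants: 10 2-ethynylanisole
Product: 12 3-(2-methoxyphenyl)propiolic acid, via lithium acetylide 11 (not isolated)
Conditions: n-BuLi, THF, −78 °C; CO2, −78 °C → rt; aq. HCl
Reagents that add atoms: n-butyllithium, [Li]CCCC (lithium of 11 only); carbon dioxide, O=C=O
Why: Deprotonation of the terminal alkyne and carboxylation of the lithium acetylide with carbon dioxide is the standard preparation of arylpropiolic acids.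

**Step 7**
Reactants: 9 3,5-dimethoxy-2,4-dimethyl-6-(trimethylsilyl)phenyl trifluoromethanesulfonate; 12 3-(2-methoxyphenyl)propiolic acid
Product: 15 5,7-dimethoxy-2-(2-methoxyphenyl)-6,8-dimethyl-4H-chromen-4-one, via aryne 13 (not isolated), via caesium ynone phenolate 14 (not isolated)
Conditions: 9 (1.5 equiv), CsF (4 equiv), THF, sealed tube, 125 °C
Reagents that add atoms: caesium fluoride, [Cs+].[F-] (counter-ion of 14 only)
Why: Fluoride attack on silicon with loss of triflate releases aryne 13; the caesium carboxylate of 12 adds through oxygen to the aryne carbon that becomes C8a, the aryl anion developing at C4a attacks the carbonyl of the aryl ester just formed through a four-membered transition state, and collapse of that adduct (a formal aryne insertion into the acid C–O bond, akin to an anionic 1,3 O→C acyl shift) gives the ortho-acyl phenolate 14. The closest known reaction type is the fluoride-induced coupling of ortho-silylaryl triflates with carboxylic acids to ortho-hydroxyaryl ketones, which with arylpropiolic acids continues to flavones. Ring C then closes by 6-endo-dig conjugate addition of the phenolate oxygen to the ynone β-carbon (C2), and protonation at C3 gives 15. No stereocentre is formed. The step needs regioselective aryne capture: the C5 methoxy group next to the aryne polarises and distorts it so that the nucleophile adds to the remote carbon (C8a) and the negative charge sits beside the C–O dipole, an electronic bias expected to outweigh the modest steric shielding of C8a by the C8 methyl group. It also needs acyl transfer to outrun protonation and 6-endo to beat 5-exo closure, which the intramolecular four-centre shift in THF and the conjugated aryl ynone should secure.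

**Step 8**
Reactants: 15 5,7-dimethoxy-2-(2-methoxyphenyl)-6,8-dimethyl-4H-chromen-4-one
Product: 17 3-hydroxy-5,7-dimethoxy-2-(2-methoxyphenyl)-6,8-dimethyl-4H-chromen-4-one, via flavone 2,3-epoxide 16 (not isolated)
Conditions: DMDO (acetone solution, excess), CH2Cl2, 0 °C → rt, dark; evaporate; p-TsOH·H2O (cat.), CH2Cl2, rt
Reagents that add atoms: dimethyldioxirane, CC1(C)OO1
Why: Dioxirane epoxidation of the flavone C2–C3 double bond followed by acid-catalysed opening of the epoxide at C2 (oxocarbenium stabilised by O1 and ring B) and loss of the C3 proton is an established epoxidation–isomerisation route to 3-hydroxyflavones, and it erases the two transient stereocentres.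

**Compound list**
1 | 2,6-dimethoxytoluene | COc1cccc(OC)c1C | starting material
2 | 2-(3,5-dimethoxy-4-methylphenyl)-4,4,5,5-tetramethyl-1,3,2-dioxaborolane (formed in the flask) | COc1cc(B2OC(C)(C)C(C)(C)O2)cc(OC)c1C | intermediate
3 | 3,5-dimethoxy-4-methylphenol | COc1cc(O)cc(OC)c1C | intermediate
4 | 6-hydroxy-2,4-dimethoxy-3-methylbenzaldehyde | COc1cc(O)c(C=O)c(OC)c1C | intermediate
5 | 3,5-dimethoxy-2,4-dimethylphenol | COc1cc(O)c(C)c(OC)c1C | intermediate
6 | 2-bromo-3,5-dimethoxy-4,6-dimethylphenol | COc1c(Br)c(O)c(C)c(OC)c1C | intermediate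
7 | (2-bromo-3,5-dimethoxy-4,6-dimethylphenoxy)trimethylsilane (formed in the flask) | COc1c(Br)c(O[Si](C)(C)C)c(C)c(OC)c1C | intermediate
8 | lithium 3,5-dimethoxy-2,4-dimethyl-6-(trimethylsilyl)phenolate (formed in the flask) | [Li+].[O-]c1c(C)c(OC)c(C)c(OC)c1[Si](C)(C)C | intermediate
9 | 3,5-dimethoxy-2,4-dimethyl-6-(trimethylsilyl)phenyl trifluoromethanesulfonate | COc1c(C)c(OC)c(C)c(OS(=O)(=O)C(F)(F)F)c1[Si](C)(C)C | intermediate
10 | 2-ethynylanisole | COc1ccccc1C#C | starting material
11 | lithium (2-methoxyphenyl)acetylide (formed in the flask) | [Li]C#Cc1ccccc1OC | intermediate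
12 | 3-(2-methoxyphenyl)propiolic acid | COc1ccccc1C#CC(=O)O | intermediate
13 | 3,5-dimethoxy-4,6-dimethylbenzyne (formed in the flask) | COC1=C(C)C(OC)=C(C)C#C1 | intermediate
14 | caesium 3,5-dimethoxy-2-[3-(2-methoxyphenyl)propioloyl]-4,6-dimethylphenolate (formed in the flask) | [Cs+].[O-]c1c(C)c(OC)c(C)c(OC)c1C(=O)C#Cc1ccccc1OC | intermediate
15 | 5,7-dimethoxy-2-(2-methoxyphenyl)-6,8-dimethyl-4H-chromen-4-one | COc1ccccc1-c1cc(=O)c2c(OC)c(C)c(OC)c(C)c2o1 | intermediate
16 | 2,3-epoxy-5,7-dimethoxy-2-(2-methoxyphenyl)-6,8-dimethylchroman-4-one (racemic, cis-fused, one enantiomer drawn; formed in the flask) | COc1ccccc1[C@]12O[C@H]1C(=O)c1c(OC)c(C)c(OC)c(C)c1O2 | intermediate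
17 | 3-hydroxy-5,7-dimethoxy-2-(2-methoxyphenyl)-6,8-dimethyl-4H-chromen-4-one | COc1ccccc1-c1oc2c(C)c(OC)c(C)c(OC)c2c(=O)c1O | target

**Step count**
Total steps: 8. Longest linear sequence: 7 steps (steps 1–5, 7 and 8, from 1).

**Steps most likely to fail**

Step 7. The carboxylate may add to the wrong aryne carbon, because the C8 methyl group shields C8a. The aryl anion may be protonated before the acyl shift, or the propiolate may lose CO2 at 125 °C before it is captured. The fallback sets out from phenol 5 and returns at flavone 15 by chalcone chemistry. Friedel–Crafts acetylation of 5 at its only free ring position (Ac2O, BF3·OEt2, 80 °C) should give 1-(2-hydroxy-4,6-dimethoxy-3,5-dimethylphenyl)ethan-1-one F1. Claisen–Schmidt condensation of F1 with 2-methoxybenzaldehyde (KOH, EtOH, rt) should give (E)-1-(2-hydroxy-4,6-dimethoxy-3,5-dimethylphenyl)-3-(2-methoxyphenyl)prop-2-en-1-one F2. Oxidative cyclisation of F2 (catalytic I2, DMSO, 130 °C) then gives 15.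

Step 8. Epoxidation of the electron-poor C2–C3 double bond, flanked by the twisted ortho-substituted ring B, may be sluggish, and prolonged exposure to the dioxirane may oxidise the electron-rich rings. The fallback sets out from 15 and returns at 17 by deprotonation and boron oxidation. LiN(i-Pr)2 (THF, −78 °C) should remove the C3 proton to give 3-lithio-5,7-dimethoxy-2-(2-methoxyphenyl)-6,8-dimethyl-4H-chromen-4-one F3. B(OMe)3 traps it as lithium trimethoxy[5,7-dimethoxy-2-(2-methoxyphenyl)-6,8-dimethyl-4-oxo-4H-chromen-3-yl]borate F4. H2O2/AcOH (0 °C → rt) oxidises the C–B bond in the same flask to give 17.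

Step 5. O-Silylation of the doubly ortho-substituted phenol or the O→C silyl migration may be incomplete, which would return debrominated phenol on work-up, and triflation of the hindered phenoxide may be slow. The fallback sets out from 5 and returns at 9 by directed ortho-metalation, bypassing the bromide. Carbamoylation (Et2NCOCl, NaH, THF) should give 3,5-dimethoxy-2,4-dimethylphenyl diethylcarbamate F5. Ortho-lithiation between the carbamate and the methoxy group (s-BuLi, TMEDA, THF, −78 °C) gives 2-(diethylcarbamoyloxy)-4,6-dimethoxy-3,5-dimethylphenyllithium F6. Quenching with TMSCl at −78 °C gives 3,5-dimethoxy-2,4-dimethyl-6-(trimethylsilyl)phenyl diethylcarbamate F7. Reductive cleavage (LiAlH4, THF, reflux) frees 3,5-dimethoxy-2,4-dimethyl-6-(trimethylsilyl)phenol F8, and Tf2O/pyridine (CH2Cl2, 0 °C) converts F8 into 9.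

**Further compounds**
F1 | step 7 | 1-(2-hydroxy-4,6-dimethoxy-3,5-dimethylphenyl)ethan-1-one | CC(=O)c1c(O)c(C)c(OC)c(C)c1OC
F2 | step 7 | (E)-1-(2-hydroxy-4,6-dimethoxy-3,5-dimethylphenyl)-3-(2-methoxyphenyl)prop-2-en-1-one | COc1ccccc1/C=C/C(=O)c1c(O)c(C)c(OC)c(C)c1OC
F3 | step 8 | 3-lithio-5,7-dimethoxy-2-(2-methoxyphenyl)-6,8-dimethyl-4H-chromen-4-one | [Li]c1c(-c2ccccc2OC)oc2c(C)c(OC)c(C)c(OC)c2c1=O
F4 | step 8 | lithium trimethoxy[5,7-dimethoxy-2-(2-methoxyphenyl)-6,8-dimethyl-4-oxo-4H-chromen-3-yl]borate | [Li+].CO[B-](OC)(OC)c1c(-c2ccccc2OC)oc2c(C)c(OC)c(C)c(OC)c2c1=O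
F5 | step 5 | 3,5-dimethoxy-2,4-dimethylphenyl diethylcarbamate | CCN(CC)C(=O)Oc1cc(OC)c(C)c(OC)c1C
F6 | step 5 | 2-(diethylcarbamoyloxy)-4,6-dimethoxy-3,5-dimethylphenyllithium | CCN(CC)C(=O)Oc1c([Li])c(OC)c(C)c(OC)c1C
F7 | step 5 | 3,5-dimethoxy-2,4-dimethyl-6-(trimethylsilyl)phenyl diethylcarbamate | CCN(CC)C(=O)Oc1c([Si](C)(C)C)c(OC)c(C)c(OC)c1C
F8 | step 5 | 3,5-dimethoxy-2,4-dimethyl-6-(trimethylsilyl)phenol | COc1c(C)c(OC)c(C)c(O)c1[Si](C)(C)C
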